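**Assumption:** catalyst-bound species (enamines and dienamines of the amine catalysts, organo-Pd and organo-Rh species) are not numbered; C1 of 9, the C=C geometry of 8 and 11, and the epoxide CH of 19 are formed as mixtures that later steps erase.

## Retrosynthetic overview

1. Target ⇐ side-chain alkene ester (epoxidation, then Meinwald rearrangement gives the ketone last) ⇐ hydroxy vinyl triflate (Pd methoxycarbonylation).
2. Key disconnection: the C9–O bond, made by a catalytic asymmetric α′-benzoyloxylation of the spiro-enone (new reaction), followed by reductive enol triflation.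
3. Cyclohexenone ring (formed second): Robinson annulation of a 2,5-trans-disubstituted cyclopentanecarbaldehyde with methyl vinyl ketone; this sets the spiro centre.
4. Cyclopentane ring (formed first): Rh hydroacylation of α-allyl-citronellal, then enol triflate → enal, then methyl cuprate for the ring methyl.
5. Stereochemistry: the side-chain methyl centre comes from (R)-citronellal; the ring CH by enamine/Pd allylation; the ring methyl and spiro centre by substrate control; C9 by the catalyst.

## Route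

**Step 1**
Reactants: 1 (R)-citronellal [(3R)-3,7-dimethyloct-6-enal]; 2 allyl acetate
Product: 3 (2R,3R)-3,7-dimethyl-2-(prop-2-en-1-yl)oct-6-enal
Conditions: Pd(PPh3)4 (5 mol %), (R)-2-[diphenyl(trimethylsilyloxy)methyl]pyrrolidine (20 mol %), DMSO/DMF, −20 °C; crude product used at once
Reagents that add atoms: none
Why: Dual enamine/Pd(0) catalysis (Tsuji–Trost α-allylation of an aldehyde), in which the E-enamine attacks the π-allyl-Pd cation on the face remote from the diaryl(silyloxy)methyl group (Re face at C2 with the R catalyst), so the catalyst sets C2 as R, while the remote trisubstituted alkene is inert.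

**Step 2**
Reactants: 3 (2R,3R)-3,7-dimethyl-2-(prop-2-en-1-yl)oct-6-enal
Product: 4 (2R)-2-[(2R)-6-methylhept-5-en-2-yl]cyclopentan-1-one
Conditions: [Rh(dppe)(acetone)2]BF4 (5 mol %), CH2Cl2, 25 °C
Reagents that add atoms: none
Why: Rh(I)-catalysed intramolecular alkene hydroacylation of a 4-pentenal closes the five-membered ring under neutral conditions, so the α-stereocentre is kept and the trisubstituted alkene (no 4-pentenal relationship) does not react.

**Step 3**
Reactants: 4 (2R)-2-[(2R)-6-methylhept-5-en-2-yl]cyclopentan-1-one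
Product: 6 (5R)-5-[(2R)-6-methylhept-5-en-2-yl]cyclopent-1-en-1-yl trifluoromethanesulfonate, via lithium enolate 5 (not isolated)
Conditions: LDA, THF, −78 °C; PhNTf2, −78 → 0 °C
Reagents that add atoms: N-phenylbis(trifluoromethanesulfonimide), O=S(=O)(N(c1ccccc1)S(=O)(=O)C(F)(F)F)C(F)(F)F
Why: Kinetic deprotonation takes the unhindered CH2 rather than the branched α-CH, and O-triflation of the enolate follows, so no stereocentre is touched.

**Step 4**
Reactants: 6 (5R)-5-[(2R)-6-methylhept-5-en-2-yl]cyclopent-1-en-1-yl trifluoromethanesulfonate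
Product: 7 (5R)-5-[(2R)-6-methylhept-5-en-2-yl]cyclopent-1-ene-1-carbaldehyde
Conditions: Pd(OAc)2, dppp (5 mol % each), CO (1 atm), Et3SiH, Et3N, DMF, 70 °C
Reagents that add atoms: carbon monoxide, [C-]#[O+]
Why: Pd-catalysed reductive carbonylation (formylation) of a vinyl triflate proceeds by oxidative addition, CO insertion and hydride transfer from the silane, with no stereocentre involved.

**Step 5**
Reactants: 7 (5R)-5-[(2R)-6-methylhept-5-en-2-yl]cyclopent-1-ene-1-carbaldehyde
Product: 9 (2S,5R)-2-methyl-5-[(2R)-6-methylhept-5-en-2-yl]cyclopentane-1-carbaldehyde (C1 epimers), via trimethylsilyl enol ether 8 (not isolated)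
Conditions: Me2CuLi, TMSCl, THF, −78 °C; then 1 M HCl, 0 °C
Reagents that add atoms: lithium dimethylcuprate, [Li+].C[Cu-]C
Why: TMSCl-accelerated cuprate 1,4-addition to the enal delivers methyl to C2 anti to the C5 side chain (held pseudoaxial by A1,2 strain with the formyl group), giving the 2,5-trans ring, and the undefined C1 is erased in step 6.

**Step 6**
Reactants: 9 (2S,5R)-2-methyl-5-[(2R)-6-methylhept-5-en-2-yl]cyclopentane-1-carbaldehyde; 10 methyl vinyl ketone
Product: 13 (1S,4R,5S)-1-methyl-4-[(2R)-6-methylhept-5-en-2-yl]spiro[4.5]dec-6-en-8-one, via pyrrolidine enamine 11 (not isolated), via keto aldehyde 12 (not isolated)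
Conditions: pyrrolidine, PhMe, 4 Å MS, 60 °C; 10, 0 → 25 °C; then AcOH/NaOAc/H2O, 70 °C
Reagents that add atoms: none
Why: Stork-enamine Robinson annulation (Michael addition, hydrolysis, intramolecular aldol condensation) in which the enone approaches the enamine carbon on the face of the small methyl group and anti to the branched side chain, so the CH2CH2 arm ends syn to methyl (5S; expected dr about 3–4:1, minor spiro epimer removed by chromatography of 13).

**Step 7**
Reactants: 13 (1S,4R,5S)-1-methyl-4-[(2R)-6-methylhept-5-en-2-yl]spiro[4.5]dec-6-en-8-one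
Product: 14 (1S,4R,5S,9S)-1-methyl-4-[(2R)-6-methylhept-5-en-2-yl]-8-oxospiro[4.5]dec-6-en-9-yl benzoate
Conditions: 9-amino-9-deoxy-epi-quinine (20 mol %), Cl3CCO2H (40 mol %), (BzO)2 (1.5 equiv), BHT (10 mol %), THF, 30 °C
Reagents that add atoms: dibenzoyl peroxide, O=C(OOC(=O)c1ccccc1)c1ccccc1
Why: Proposed new method: primary-amine-catalysed α′-benzoyloxylation of a 4,4-disubstituted cyclohex-2-enone, in which the iminium of the C8 ketone cannot enolise toward the quaternary C5 and so gives only the cross-conjugated 8-amino-6,8-diene, whose C9 attacks the O–O bond of the peroxide held by the protonated quinuclidine on the Si face (9S, catalyst-controlled because the spiro stereocentres are remote; the quinidine-derived pseudo-enantiomer is used if the sense proves opposite), and hydrolysis releases 14; the closest known reaction type is the cinchona-primary-amine/acid-catalysed α-benzoyloxylation of saturated cyclic ketones with dibenzoyl peroxide, together with amine-catalysed α′-functionalisation of cyclohexenones through 2-aminodienes.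

**Step 8**
Reactants: 14 (1S,4R,5S,9S)-1-methyl-4-[(2R)-6-methylhept-5-en-2-yl]-8-oxospiro[4.5]dec-6-en-9-yl benzoate
Product: 17 (1S,4R,5S,9S)-9-hydroxy-1-methyl-4-[(2R)-6-methylhept-5-en-2-yl]spiro[4.5]dec-7-en-8-yl trifluoromethanesulfonate, via lithium enolate 15 (not isolated), via benzoate triflate 16 (not isolated)
Conditions: L-Selectride, THF, −78 °C; Comins' reagent, −78 °C; then DIBAL-H (3 equiv), −78 °C; Rochelle salt
Reagents that add atoms: N-(5-chloropyridin-2-yl)bis(trifluoromethanesulfonimide), O=S(=O)(N(c1ccc(Cl)cn1)S(=O)(=O)C(F)(F)F)C(F)(F)F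
Why: Conjugate reduction of the β-unsubstituted enone gives the C7–C8 enolate regiospecifically (the former formyl carbon becomes CH2), O-triflation traps it, and DIBAL-H then cleaves the benzoate reductively without touching the vinyl triflate, so no allylic ester reaches the Pd step and no stereocentre changes.

**Step 9**
Reactants: 17 (1S,4R,5S,9S)-9-hydroxy-1-methyl-4-[(2R)-6-methylhept-5-en-2-yl]spiro[4.5]dec-7-en-8-yl trifluoromethanesulfonate
Product: 18 methyl (1S,4R,5S,9S)-9-hydroxy-1-methyl-4-[(2R)-6-methylhept-5-en-2-yl]spiro[4.5]dec-7-ene-8-carboxylate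
Conditions: Pd(OAc)2, dppf (5 mol % each), CO (1 atm), MeOH, Et3N, DMF, 40 °C
Reagents that add atoms: carbon monoxide, [C-]#[O+]; methanol, CO
Why: Pd-catalysed methoxycarbonylation of a vinyl triflate tolerates the free secondary alcohol and leaves every stereocentre untouched.

**Step 10**
Reactants: 18 methyl (1S,4R,5S,9S)-9-hydroxy-1-methyl-4-[(2R)-6-methylhept-5-en-2-yl]spiro[4.5]dec-7-ene-8-carboxylate
Product: 19 methyl (1S,4R,5S,9S)-4-[(2R)-4-(3,3-dimethyloxiran-2-yl)butan-2-yl]-9-hydroxy-1-methylspiro[4.5]dec-7-ene-8-carboxylate (both epoxide epimers)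
Conditions: mCPBA, NaHCO3, CH2Cl2, 0 °C
Reagents that add atoms: 3-chloroperoxybenzoic acid, O=C(OO)c1cccc(Cl)c1
Why: Prilezhaev epoxidation takes the electron-rich trisubstituted alkene and not the ester-conjugated one, and the new epoxide centre is uncontrolled but is destroyed in step 11.

**Step 11**
Reactants: 19 methyl (1S,4R,5S,9S)-4-[(2R)-4-(3,3-dimethyloxiran-2-yl)butan-2-yl]-9-hydroxy-1-methylspiro[4.5]dec-7-ene-8-carboxylate
Product: 20 methyl (1S,4R,5S,9S)-9-hydroxy-1-methyl-4-[(2R)-6-methyl-5-oxoheptan-2-yl]spiro[4.5]dec-7-ene-8-carboxylate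
Conditions: BF3·OEt2 (0.3 equiv), CH2Cl2, −78 → −30 °C
Reagents that add atoms: none
Why: Meinwald rearrangement, in which the Lewis acid opens the epoxide at the tertiary carbon and a 1,2-hydride shift gives the isopropyl ketone, removing the epoxide stereocentre and leaving the other five unchanged.

## Compound list

1 | (R)-citronellal | O=CC[C@H](C)CCC=C(C)C | starting material
2 | allyl acetate | C=CCOC(C)=O | starting material
3 | (2R,3R)-3,7-dimethyl-2-(prop-2-en-1-yl)oct-6-enal | O=C[C@@H]([C@H](C)CCC=C(C)C)CC=C | intermediate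
4 | (2R)-2-[(2R)-6-methylhept-5-en-2-yl]cyclopentan-1-one | O=C1[C@@H]([C@H](C)CCC=C(C)C)CCC1 | intermediate
5 | lithium (5R)-5-[(2R)-6-methylhept-5-en-2-yl]cyclopent-1-en-1-olate | [Li]OC1=CCC[C@@H]1[C@H](C)CCC=C(C)C | intermediate
6 | (5R)-5-[(2R)-6-methylhept-5-en-2-yl]cyclopent-1-en-1-yl trifluoromethanesulfonate | O=S(=O)(OC1=CCC[C@@H]1[C@H](C)CCC=C(C)C)C(F)(F)F | intermediate
7 | (5R)-5-[(2R)-6-methylhept-5-en-2-yl]cyclopent-1-ene-1-carbaldehyde | O=CC1=CCC[C@@H]1[C@H](C)CCC=C(C)C | intermediate
8 | trimethyl({(2S,5R)-2-methyl-5-[(2R)-6-methylhept-5-en-2-yl]cyclopentylidene}methoxy)silane (E/Z mixture) | C[Si](C)(C)OC=C1[C@@H]([C@H](C)CCC=C(C)C)CC[C@@H]1C | intermediate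
9 | (2S,5R)-2-methyl-5-[(2R)-6-methylhept-5-en-2-yl]cyclopentane-1-carbaldehyde (C1 epimers) | O=CC1[C@@H]([C@H](C)CCC=C(C)C)CC[C@@H]1C | intermediate
10 | methyl vinyl ketone | CC(=O)C=C | starting material
11 | 1-({(2S,5R)-2-methyl-5-[(2R)-6-methylhept-5-en-2-yl]cyclopentylidene}methyl)pyrrolidine (E/Z mixture) | C1CCN(C1)C=C2[C@@H]([C@H](C)CCC=C(C)C)CC[C@@H]2C | intermediate
12 | (1R,2S,5R)-2-methyl-5-[(2R)-6-methylhept-5-en-2-yl]-1-(3-oxobutyl)cyclopentane-1-carbaldehyde | O=C[C@@]1(CCC(C)=O)[C@@H]([C@H](C)CCC=C(C)C)CC[C@@H]1C | intermediate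
13 | (1S,4R,5S)-1-methyl-4-[(2R)-6-methylhept-5-en-2-yl]spiro[4.5]dec-6-en-8-one | O=C1C=C[C@@]2(CC1)[C@@H]([C@H](C)CCC=C(C)C)CC[C@@H]2C | intermediate
14 | (1S,4R,5S,9S)-1-methyl-4-[(2R)-6-methylhept-5-en-2-yl]-8-oxospiro[4.5]dec-6-en-9-yl benzoate | O=C1C=C[C@@]2(C[C@@H]1OC(=O)c3ccccc3)[C@@H]([C@H](C)CCC=C(C)C)CC[C@@H]2C | intermediate
15 | lithium (1S,4R,5S,9S)-9-(benzoyloxy)-1-methyl-4-[(2R)-6-methylhept-5-en-2-yl]spiro[4.5]dec-7-en-8-olate | [Li]OC1=CC[C@@]2(C[C@@H]1OC(=O)c3ccccc3)[C@@H]([C@H](C)CCC=C(C)C)CC[C@@H]2C | intermediate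
16 | (1S,4R,5S,9S)-1-methyl-4-[(2R)-6-methylhept-5-en-2-yl]-8-[(trifluoromethanesulfonyl)oxy]spiro[4.5]dec-7-en-9-yl benzoate | O=S(=O)(OC1=CC[C@@]2(C[C@@H]1OC(=O)c3ccccc3)[C@@H]([C@H](C)CCC=C(C)C)CC[C@@H]2C)C(F)(F)F | intermediate
17 | (1S,4R,5S,9S)-9-hydroxy-1-methyl-4-[(2R)-6-methylhept-5-en-2-yl]spiro[4.5]dec-7-en-8-yl trifluoromethanesulfonate | O=S(=O)(OC1=CC[C@@]2(C[C@@H]1O)[C@@H]([C@H](C)CCC=C(C)C)CC[C@@H]2C)C(F)(F)F | intermediate
18 | methyl (1S,4R,5S,9S)-9-hydroxy-1-methyl-4-[(2R)-6-methylhept-5-en-2-yl]spiro[4.5]dec-7-ene-8-carboxylate | COC(=O)C1=CC[C@@]2(C[C@@H]1O)[C@@H]([C@H](C)CCC=C(C)C)CC[C@@H]2C | intermediate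
19 | methyl (1S,4R,5S,9S)-4-[(2R)-4-(3,3-dimethyloxiran-2-yl)butan-2-yl]-9-hydroxy-1-methylspiro[4.5]dec-7-ene-8-carboxylate (both epoxide epimers) | COC(=O)C1=CC[C@@]2(C[C@@H]1O)[C@@H]([C@H](C)CCC3OC3(C)C)CC[C@@H]2C | intermediate
20 | methyl (1S,4R,5S,9S)-9-hydroxy-1-methyl-4-[(2R)-6-methyl-5-oxoheptan-2-yl]spiro[4.5]dec-7-ene-8-carboxylate | COC(=O)C1=CC[C@@]2(C[C@@H]1O)[C@@H]([C@H](C)CCC(=O)C(C)C)CC[C@@H]2C | target

## Totals

Total step count: 11. Longest linear sequence: 11 steps, from (R)-citronellal.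

## The three steps most likely to fail

**Step 7 (the new α′-benzoyloxylation).** The peroxide may oxidise the amine catalyst, the hindered enone may form the dienamine slowly, or face selectivity at C9 may be low. The fallback uses known chemistry and sets out from 13. Kinetic deprotonation with LDA in THF at −78 °C gives the lithium cross-conjugated dienolate F1. This is hydroxylated at −78 °C with an enantiopure (camphorsulfonyl)oxaziridine (reagent-controlled enolate hydroxylation, which leaves the isolated alkene alone) to give the α′-hydroxy enone F2; the minor C9 epimer is removed here. Benzoyl chloride, pyridine and DMAP then convert F2 into 14, where the route resumes.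

**Step 6 (facial selectivity at the spiro centre).** Only a methyl group versus a sec-alkyl group differentiates the two faces, so the dr may be too low. The fallback sets out from 9 and replaces substrate control by auxiliary control. Condensation with (S)-1-phenylethylamine gives the imine F3. F3 adds to 10 through its secondary-enamine tautomer in a compact, internally proton-transferring transition state (chiral-imine Michael addition) to give the keto imine F4; the auxiliary antipode is chosen to reinforce the intrinsic anti-to-side-chain preference. Aqueous acetic acid hydrolyses F4 to 12, which is isolated and closed to 13 with KOH in methanol.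

**Step 8 (reductive enol triflation beside a benzoate).** L-Selectride may reduce the carbonyl 1,2 because the β-carbon is neopentylic, or the enolate may take the neighbouring benzoyl group. The fallback sets out from 14. Copper hydride-catalysed conjugate hydrosilylation (Stryker's reagent, Et3SiH, toluene) gives the triethylsilyl enol ether F5 without a free enolate. CsF and PhNTf2 in DME convert F5 into 16, and DIBAL-H at −78 °C then gives 17 as in the main route.

## Further compounds

F1 | step 7 | lithium (1S,4R,5S)-1-methyl-4-[(2R)-6-methylhept-5-en-2-yl]spiro[4.5]deca-6,8-dien-8-olate | [Li]OC1=CC[C@]2(C=C1)[C@@H]([C@H](C)CCC=C(C)C)CC[C@@H]2C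
F2 | step 7 | (1S,4R,5S,9S)-9-hydroxy-1-methyl-4-[(2R)-6-methylhept-5-en-2-yl]spiro[4.5]dec-6-en-8-one | O=C1C=C[C@@]2(C[C@@H]1O)[C@@H]([C@H](C)CCC=C(C)C)CC[C@@H]2C
F3 | step 6 | N-[(1S)-1-phenylethyl]imine of aldehyde 9 | C[C@@H](c1ccccc1)N=CC2[C@@H]([C@H](C)CCC=C(C)C)CC[C@@H]2C
F4 | step 6 | N-[(1S)-1-phenylethyl]imine of keto aldehyde 12 | C[C@@H](c1ccccc1)N=C[C@@]2(CCC(C)=O)[C@@H]([C@H](C)CCC=C(C)C)CC[C@@H]2C
F5 | step 8 | (1S,4R,5S,9S)-1-methyl-4-[(2R)-6-methylhept-5-en-2-yl]-8-[(triethylsilyl)oxy]spiro[4.5]dec-7-en-9-yl benzoate | CC[Si](CC)(CC)OC1=CC[C@@]2(C[C@@H]1OC(=O)c3ccccc3)[C@@H]([C@H](C)CCC=C(C)C)CC[C@@H]2C
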